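**Plan**

- Retrosynthesis: the O6 benzyl-type ether is cut last. The C3–O(ester) and O1–C7a bonds are then cut together, giving a trans aryl isopropenyl oxirane that carries fluorine on the future C7a, plus (Z)-2-(acetoxymethyl)but-2-enoic acid.
- Enabling feature: O1 on C7a lies para to the C5 acetyl group, so a fluoride at C7a is open to SNAr. The trans C2–O1 / C3–O-acyl pair on the dihydrofuran ring is what anti opening of a trans oxirane at its benzylic carbon leaves behind.
- The oxirane goes back to an E styrenyl tertiary allylic alcohol (epoxidation, then dehydration to the isopropenyl group), and that to an aryl bromide and 2-methylbut-3-en-2-ol (Heck). The acid goes back to crotonaldehyde.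
- Forward: the benzene ring is bought, the oxirane ring is made in step 3, and the dihydrofuran ring closes in step 9, where the two fragments are joined.
- Stereochemistry: both oxirane centres come from a Shi epoxidation with the L-configured ketone. C2 is carried through unchanged and C3 arises by inversion in step 9. The Z double bond is fixed in the iodoenal of step 5 and kept by retention.

Key step: step 9

Remark: the ketone catalyst of step 3 is the mirror image of the common D-fructose-derived one; it is assumed to be at hand (it can be prepared from L-sorbose) and is used in substoichiometric amount.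

**Route**

Step 1
Reactants: 1 1-(5-bromo-4-fluoro-2-hydroxyphenyl)ethanone; 2 4-methoxybenzyl chloride
Product: 3 1-[5-bromo-4-fluoro-2-(4-methoxybenzyloxy)phenyl]ethanone
Conditions: K2CO3, DMF, 50 °C
Reagents that add atoms: none
Why: Williamson ether synthesis, in which K2CO3 deprotonates the hydrogen-bonded phenol and the phenoxide is O-alkylated by the benzylic chloride at a temperature too low for intermolecular displacement of the aryl fluoride.

Step 2
Reactants: 3 1-[5-bromo-4-fluoro-2-(4-methoxybenzyloxy)phenyl]ethanone; 4 2-methylbut-3-en-2-ol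
Product: 5 1-[4-fluoro-5-[(E)-3-hydroxy-3-methylbut-1-en-1-yl]-2-(4-methoxybenzyloxy)phenyl]ethanone
Conditions: Pd(OAc)2 (cat.), P(o-tolyl)3, Et3N, MeCN, 85 °C
Reagents that add atoms: none
Why: Mizoroki–Heck reaction, in which the aryl–palladium species adds to the unsubstituted alkene terminus and syn β-hydride elimination gives the E alkene, while the tertiary carbinol has no carbinol hydrogen and so cannot be isomerised to a ketone.

Step 3
Reactants: 5 1-[4-fluoro-5-[(E)-3-hydroxy-3-methylbut-1-en-1-yl]-2-(4-methoxybenzyloxy)phenyl]ethanone
Product: 6 1-[4-fluoro-5-[(2S,3R)-3-(2-hydroxypropan-2-yl)oxiran-2-yl]-2-(4-methoxybenzyloxy)phenyl]ethanone (trans oxirane)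
Conditions: 1,2:4,5-di-O-isopropylidene-β-L-erythro-2,3-hexodiulo-2,6-pyranose (0.3 equiv), Oxone (2KHSO5·KHSO4·K2SO4), K2CO3, Bu4NHSO4, MeCN/CH2(OMe)2, aq. Na2B4O7/Na2H2EDTA buffer, 0 °C
Reagents that add atoms: potassium peroxymonosulfate (KHSO5, the oxidant in Oxone), [K+].[O-]S(=O)(=O)OO
Why: Shi asymmetric epoxidation through the chiral dioxirane and a spiro transition state, a reaction class at its best with trans-disubstituted aryl alkenes and tolerant of a free hydroxyl group; the L-configured ketone delivers oxygen to the face opposite to that used by the D-fructose ketone (which gives the R,R oxirane from trans-β-methylstyrene), setting S at the benzylic and R at the carbinol-bearing oxirane carbon.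

Step 4
Reactants: 6 1-[4-fluoro-5-[(2S,3R)-3-(2-hydroxypropan-2-yl)oxiran-2-yl]-2-(4-methoxybenzyloxy)phenyl]ethanone
Product: 7 1-[4-fluoro-2-(4-methoxybenzyloxy)-5-[(2S,3S)-3-(prop-1-en-2-yl)oxiran-2-yl]phenyl]ethanone (trans oxirane)
Conditions: Martin sulfurane (Ph2S[OC(CF3)2Ph]2), CH2Cl2, 0 °C to rt
Reagents that add atoms: none
Why: dehydration of a tertiary alcohol with Martin sulfurane via the alkoxysulfonium ion at or below room temperature, conditions that leave oxiranes intact; only the methyl hydrogens can be lost, because the one other β-hydrogen sits on the oxirane carbon and its removal would give a strained alkylidene oxirane, so neither stereocentre is touched.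

Step 5
Reactants: 8 (E)-but-2-enal (crotonaldehyde)
Product: 9 (Z)-2-iodobut-2-enal
Conditions: I2, K2CO3, 4-(dimethylamino)pyridine (cat.), THF/H2O, rt
Reagents that add atoms: iodine, II
Why: α-iodination of an enal by a Morita–Baylis–Hillman-type sequence (conjugate addition of the pyridine, iodination of the enolate, elimination), which should give the thermodynamically preferred Z isomer with iodine cis to the methyl group.

Step 6
Reactants: 9 (Z)-2-iodobut-2-enal
Product: 10 (Z)-2-iodobut-2-en-1-ol
Conditions: NaBH4, THF/H2O, 0 °C
Reagents that add atoms: none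
Why: borohydride 1,2-reduction of the aldehyde, which leaves the alkenyl iodide and the double-bond geometry untouched at 0 °C.

Step 7
Reactants: 10 (Z)-2-iodobut-2-en-1-ol
Product: 12 (Z)-2-(hydroxymethyl)but-2-enoic acid, via dilithium species 11 (not isolated)
Conditions: t-BuLi (3 equiv), Et2O, −78 °C; CO2, −78 °C to rt; aq. HCl
Reagents that add atoms: carbon dioxide, O=C=O
Why: deprotonation followed by iodine–lithium exchange should give the alkenyllithium 11 with retention of geometry (configurationally stable at −78 °C), and carboxylation with CO2 also proceeds with retention, so the carboxyl group ends cis to the methyl group (Z).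

Step 8
Reactants: 12 (Z)-2-(hydroxymethyl)but-2-enoic acid
Product: 13 (Z)-2-(acetoxymethyl)but-2-enoic acid
Conditions: AcCl, CH2Cl2, 0 °C to rt
Reagents that add atoms: acetyl chloride, CC(Cl)=O
Why: O-acetylation of a hydroxy acid with an acyl chloride in the absence of base, in which the primary alcohol is esterified, no amine is present that could add to the enoate and scramble its geometry, and any mixed anhydride is hydrolysed on aqueous work-up.

Step 9
Reactants: 7 1-[4-fluoro-2-(4-methoxybenzyloxy)-5-[(2S,3S)-3-(prop-1-en-2-yl)oxiran-2-yl]phenyl]ethanone; 13 (Z)-2-(acetoxymethyl)but-2-enoic acid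
Product: 16 (2S,3R)-5-acetyl-6-(4-methoxybenzyloxy)-2-(prop-1-en-2-yl)-2,3-dihydro-1-benzofuran-3-yl (Z)-2-(acetoxymethyl)but-2-enoate, via cesium carboxylate 14 (not isolated), via ring-opened cesium alkoxide 15 (not isolated)
Conditions: 13 (1.2 equiv), Cs2CO3 (2 equiv), 4 Å molecular sieves, DMF, rt; then 7, 45 to 70 °C
Reagents that add atoms: none
Why: Proposed new method: the cesium carboxylate 14 should attack the benzylic oxirane carbon (the future C3) from the side opposite its C–O bond in a loose SN2 transition state, giving the C3 ester with inversion and releasing the C2 alkoxide 15, which adds to C7a in a 5-exo-trig addition–elimination (SNAr) through a Meisenheimer adduct stabilised by the para C5 acetyl group and then expels fluoride. The closest known reaction types are the stereospecific opening of aryl oxiranes by carboxylates at the benzylic carbon and the base-mediated intramolecular SNAr of 2-(2-fluoroaryl)ethanols that carry a para acyl group; their coupling in one flask on an aryl vinyl oxirane is the untested part. The new C3 stereocentre is fixed as R by inversion of the S benzylic centre of 7 (substrate control), while C2 keeps its oxirane oxygen and its S configuration, so the trans oxirane maps onto the trans ring. The step needs attack at the benzylic carbon and not at the allylic carbon or at the terminal CH2 (SN2'); the alkoxy group para to the benzylic carbon stabilises positive charge in the transition state, and the methyl branch of the isopropenyl group screens the other two sites. A reversible 1,2-acyl shift between the two oxygens should do no harm, because only the C2 alkoxide can reach C7a through a five-membered ring and the irreversible loss of fluoride drains the equilibrium; the Z acid reacts as a nucleophile and is never activated, so its geometry is not put at risk.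

Step 10
Reactants: 16 (2S,3R)-5-acetyl-6-(4-methoxybenzyloxy)-2-(prop-1-en-2-yl)-2,3-dihydro-1-benzofuran-3-yl (Z)-2-(acetoxymethyl)but-2-enoate
Product: 17 (2S,3R)-5-acetyl-6-hydroxy-2-(prop-1-en-2-yl)-2,3-dihydro-1-benzofuran-3-yl (Z)-2-(acetoxymethyl)but-2-enoate
Conditions: DDQ, CH2Cl2/pH 7 phosphate buffer, 0 °C to rt
Reagents that add atoms: none
Why: oxidative cleavage of a 4-methoxybenzyl ether by DDQ (charge-transfer complex, benzylic hydride abstraction, hydrolysis of the oxocarbenium ion); the buffer takes up the acidic hydroquinone so that the ionisable C3 ester and the isopropenyl group should survive, and the phenol is released in neutral form, hydrogen-bonded to the C5 acetyl group.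

**Compound list**

1 | 1-(5-bromo-4-fluoro-2-hydroxyphenyl)ethanone | CC(=O)c1cc(Br)c(F)cc1O | starting material
2 | 4-methoxybenzyl chloride | COc1ccc(CCl)cc1 | starting material
3 | 1-[5-bromo-4-fluoro-2-(4-methoxybenzyloxy)phenyl]ethanone | CC(=O)c1cc(Br)c(F)cc1OCc1ccc(OC)cc1 | intermediate
4 | 2-methylbut-3-en-2-ol | C=CC(C)(C)O | starting material
5 | 1-[4-fluoro-5-[(E)-3-hydroxy-3-methylbut-1-en-1-yl]-2-(4-methoxybenzyloxy)phenyl]ethanone | CC(=O)c1cc(/C=C/C(C)(C)O)c(F)cc1OCc1ccc(OC)cc1 | intermediate
6 | 1-[4-fluoro-5-[(2S,3R)-3-(2-hydroxypropan-2-yl)oxiran-2-yl]-2-(4-methoxybenzyloxy)phenyl]ethanone (trans oxirane) | CC(C)(O)[C@@H]1O[C@H]1c2cc(C(C)=O)c(OCc3ccc(OC)cc3)cc2F | intermediate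
7 | 1-[4-fluoro-2-(4-methoxybenzyloxy)-5-[(2S,3S)-3-(prop-1-en-2-yl)oxiran-2-yl]phenyl]ethanone (trans oxirane) | C=C(C)[C@@H]1O[C@H]1c2cc(C(C)=O)c(OCc3ccc(OC)cc3)cc2F | intermediate
8 | (E)-but-2-enal (crotonaldehyde) | C/C=C/C=O | starting material
9 | (Z)-2-iodobut-2-enal | C/C=C(\I)C=O | intermediate
10 | (Z)-2-iodobut-2-en-1-ol | C/C=C(\I)CO | intermediate
11 | lithium (E)-2-lithiobut-2-en-1-olate (lithium cis to the methyl group; formed in the flask) | C/C=C(\[Li])CO[Li] | intermediate
12 | (Z)-2-(hydroxymethyl)but-2-enoic acid | C/C=C(\C(=O)O)CO | intermediate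
13 | (Z)-2-(acetoxymethyl)but-2-enoic acid | C/C=C(\C(=O)O)COC(C)=O | intermediate
14 | cesium (Z)-2-(acetoxymethyl)but-2-enoate (formed in the flask) | C/C=C(\C(=O)[O-])COC(C)=O.[Cs+] | intermediate
15 | cesium (1R,2S)-1-[5-acetyl-2-fluoro-4-(4-methoxybenzyloxy)phenyl]-1-{[(Z)-2-(acetoxymethyl)but-2-enoyl]oxy}-3-methylbut-3-en-2-olate (formed in the flask) | C=C(C)[C@H]([O-])[C@H](OC(=O)/C(=C\C)COC(C)=O)c1cc(C(C)=O)c(OCc2ccc(OC)cc2)cc1F.[Cs+] | intermediate
16 | (2S,3R)-5-acetyl-6-(4-methoxybenzyloxy)-2-(prop-1-en-2-yl)-2,3-dihydro-1-benzofuran-3-yl (Z)-2-(acetoxymethyl)but-2-enoate | C=C(C)[C@@H]1Oc2cc(OCc3ccc(OC)cc3)c(C(C)=O)cc2[C@H]1OC(=O)/C(=C\C)COC(C)=O | intermediate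
17 | (2S,3R)-5-acetyl-6-hydroxy-2-(prop-1-en-2-yl)-2,3-dihydro-1-benzofuran-3-yl (Z)-2-(acetoxymethyl)but-2-enoate | C=C(C)[C@@H]1Oc2cc(O)c(C(C)=O)cc2[C@H]1OC(=O)/C(=C\C)COC(C)=O | target

**Count and risks**

Total step count: 10. Longest linear sequence: 6 steps (steps 1, 2, 3, 4, 9, 10; the acid branch, steps 5 to 8 followed by 9 and 10, is equally long).

Steps most likely to fail:

1. Step 9. The carboxylate may attack the allylic oxirane carbon or the terminal methylene instead of the benzylic carbon. The benzylic centre may ionise and lose the clean inversion. Ring closure may also lag behind acetate transfer or conjugate addition of the alkoxide. The fallback uses known reactions only, sets out from 7 and comes back at 16. Acid-catalysed hydrolysis of 7 (HClO4 cat., THF/H2O, 0 °C) should open the oxirane at the benzylic carbon with inversion and give the anti diol 1-[5-[(1R,2S)-1,2-dihydroxy-3-methylbut-3-en-1-yl]-4-fluoro-2-(4-methoxybenzyloxy)phenyl]ethanone F1. KOt-Bu in THF at 0 °C should then close the ring by intramolecular SNAr of the C2 alkoxide (the benzylic alkoxide cannot reach C7a) to the trans alcohol 1-[(2S,3R)-3-hydroxy-6-(4-methoxybenzyloxy)-2-(prop-1-en-2-yl)-2,3-dihydro-1-benzofuran-5-yl]ethanone F2. For a Yamaguchi esterification, acid 13 is converted with 2,4,6-trichlorobenzoyl chloride and Et3N into the mixed anhydride (Z)-2-(acetoxymethyl)but-2-enoic 2,4,6-trichlorobenzoic anhydride F3, which should acylate F2 in warm toluene without a nucleophilic amine, so that the Z geometry is kept, and give 16 with retention at C3.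

2. Step 4. Ionisation of the alkoxysulfonium ion next to the oxirane may be slow, or may trigger opening or rearrangement of the electron-rich aryl oxirane. The fallback reverses the order of dehydration and epoxidation, sets out from 5 and comes back at 7. Dehydration of the allylic tertiary alcohol 5 with the same sulfurane should be easy and give the diene (E)-1-[4-fluoro-2-(4-methoxybenzyloxy)-5-(3-methylbuta-1,3-dien-1-yl)phenyl]ethanone F4. Shi monoepoxidation of this conjugated diene with the same L-configured ketone, a known reaction class, should then give 7. It relies on the catalyst favouring the trans-disubstituted styrenyl double bond over the 1,1-disubstituted one, which is the weak point of this alternative.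

3. Step 10. Hydride abstraction from the ether of an electron-poor phenol may be slow, leaving time for acid-induced loss of the C3 ester (aromatisation of the furan ring) or oxidation at the allylic C2–H. The fallback sets out from 16 and comes back at 17 by a different reaction type, with no new compound (F0). It is a chelation-directed Lewis acid dealkylation with MgBr2·OEt2 and Me2S in CH2Cl2 at rt. Magnesium should bridge the C5 carbonyl oxygen and O6, so the benzyl–oxygen bond breaks heterolytically and the sulfide takes up the benzyl cation, with neither an oxidant nor a Brønsted acid present.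

**Further compounds**

F1 | step 9 | 1-[5-[(1R,2S)-1,2-dihydroxy-3-methylbut-3-en-1-yl]-4-fluoro-2-(4-methoxybenzyloxy)phenyl]ethanone | C=C(C)[C@H](O)[C@H](O)c1cc(C(C)=O)c(OCc2ccc(OC)cc2)cc1F
F2 | step 9 | 1-[(2S,3R)-3-hydroxy-6-(4-methoxybenzyloxy)-2-(prop-1-en-2-yl)-2,3-dihydro-1-benzofuran-5-yl]ethanone | C=C(C)[C@@H]1Oc2cc(OCc3ccc(OC)cc3)c(C(C)=O)cc2[C@H]1O
F3 | step 9 | (Z)-2-(acetoxymethyl)but-2-enoic 2,4,6-trichlorobenzoic anhydride | C/C=C(\C(=O)OC(=O)c1c(Cl)cc(Cl)cc1Cl)COC(C)=O
F4 | step 4 | (E)-1-[4-fluoro-2-(4-methoxybenzyloxy)-5-(3-methylbuta-1,3-dien-1-yl)phenyl]ethanone | C=C(C)/C=C/c1cc(C(C)=O)c(OCc2ccc(OC)cc2)cc1F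
F0 | step 10 | none | none
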